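**Retrosynthetic overview**
- Target 16 ← Stille prenylation at C5' of bromo-diphenol 14 ← BCl3 removal of both isopropyl ethers from 13. The prenyl group is added last because its alkene would not survive the acid steps.
- 13 ← closure of the C4–C4a bond by intramolecular Friedel–Crafts acylation of the β-aryloxy-α-arylacrylic acid 11. The feature used is that the C4 carbonyl sits on C4a, which is ortho to O1 and para to the C7 oxygen of the resorcinol-type A ring, so C4a is the natural nucleophile once the O1–C2=C3 enol ether exists.
- 11 ← vinylic substitution of β-chloroacrylate 8 by 3-isopropoxyphenol 9, then saponification; 8 ← formylation and deoxychlorination of bromo arylacetate 6.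
- 6 ← paeonol 1 by O-isopropylation, Willgerodt–Kindler homologation, bromination para to the isopropoxy group and esterification.
- Rings A and B are bought as benzene rings; only the pyranone ring C is formed, in step 10.

Key step: step 10

Remarks on the chemistry: the target has no stereocentre and no stereogenic double bond, so "single enantiomer" is taken to mean the achiral compound as drawn. 3-Isopropoxyphenol is taken as a purchasable starting material; it is otherwise available by mono-alkylation of resorcinol.

**Step 1**
Reactants: 1 paeonol (2-hydroxy-4-methoxyacetophenone)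
Product: 2 1-(2-isopropoxy-4-methoxyphenyl)ethan-1-one
Conditions: 2-bromopropane, K2CO3, DMF, 70 °C
Reagents that add atoms: 2-bromopropane, CC(C)Br
Why: Williamson ether synthesis on the only phenol, giving an isopropyl ether that BCl3 should later cleave without touching the methyl ether.

**Step 2**
Reactants: 2 1-(2-isopropoxy-4-methoxyphenyl)ethan-1-one
Product: 3 2-(2-isopropoxy-4-methoxyphenyl)-1-(morpholin-4-yl)ethane-1-thione
Conditions: S8, morpholine, 130 °C
Reagents that add atoms: sulfur, S1SSSSSSS1; morpholine, C1COCCN1
Why: Willgerodt–Kindler reaction, which moves the oxidised carbon of the aryl methyl ketone to the chain terminus as a thioamide; the aryl ethers are inert to sulfur and amine.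

**Step 3**
Reactants: 3 2-(2-isopropoxy-4-methoxyphenyl)-1-(morpholin-4-yl)ethane-1-thione
Product: 4 2-(2-isopropoxy-4-methoxyphenyl)acetic acid
Conditions: KOH, EtOH/H2O, reflux; then aq. HCl
Reagents that add atoms: water (as aqueous potassium hydroxide), O
Why: alkaline hydrolysis of the thioamide, the standard second stage of the Willgerodt–Kindler homologation, should give the arylacetic acid.

**Step 4**
Reactants: 4 2-(2-isopropoxy-4-methoxyphenyl)acetic acid
Product: 5 2-(5-bromo-2-isopropoxy-4-methoxyphenyl)acetic acid
Conditions: NBS, MeCN, 0 °C to rt, dark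
Reagents that add atoms: N-bromosuccinimide, O=C1CCC(=O)N1Br
Why: electrophilic aromatic bromination should go to C5, which is para to the isopropoxy and ortho to the methoxy group, whereas C3 is flanked by both ethers and C6 is meta to both.

**Step 5**
Reactants: 5 2-(5-bromo-2-isopropoxy-4-methoxyphenyl)acetic acid
Product: 6 methyl 2-(5-bromo-2-isopropoxy-4-methoxyphenyl)acetate
Conditions: MeOH, cat. H2SO4, reflux
Reagents that add atoms: methanol, CO
Why: Fischer esterification; catalytic acid in methanol does not cleave aryl isopropyl ethers.

**Step 6**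
Reactants: 6 methyl 2-(5-bromo-2-isopropoxy-4-methoxyphenyl)acetate
Product: 7 methyl (Z)-2-(5-bromo-2-isopropoxy-4-methoxyphenyl)-3-hydroxyacrylate (enol form of the α-formyl ester)
Conditions: NaH, HCO2Me, THF, 0 °C to rt; then cold aq. HCl
Reagents that add atoms: methyl formate, COC=O
Why: crossed Claisen condensation (C-formylation) of the only enolisable ester with non-enolisable methyl formate, driven by deprotonation of the product.

**Step 7**
Reactants: 7 methyl (Z)-2-(5-bromo-2-isopropoxy-4-methoxyphenyl)-3-hydroxyacrylate
Product: 8 methyl 2-(5-bromo-2-isopropoxy-4-methoxyphenyl)-3-chloroacrylate (E/Z mixture, used as such)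
Conditions: (COCl)2, DMF, CH2Cl2, 0 °C to rt
Reagents that add atoms: oxalyl chloride, O=C(Cl)C(Cl)=O
Why: Vilsmeier-type deoxychlorination of a 1,3-dicarbonyl enol, in which the chloroiminium salt activates the enol oxygen and chloride replaces it at the β-carbon by addition–elimination.

**Step 8**
Reactants: 8 methyl 2-(5-bromo-2-isopropoxy-4-methoxyphenyl)-3-chloroacrylate; 9 3-isopropoxyphenol
Product: 10 methyl (E)-2-(5-bromo-2-isopropoxy-4-methoxyphenyl)-3-(3-isopropoxyphenoxy)acrylate
Conditions: K2CO3, DMF, 60 °C
Reagents that add atoms: none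
Why: nucleophilic vinylic substitution (addition–elimination) in which the phenoxide adds to the β-carbon and the aryl-stabilised ester enolate expels chloride; rotation in that enolate should bring both chloride isomers to the more stable E enol ether.

**Step 9**
Reactants: 10 methyl (E)-2-(5-bromo-2-isopropoxy-4-methoxyphenyl)-3-(3-isopropoxyphenoxy)acrylate
Product: 11 (E)-2-(5-bromo-2-isopropoxy-4-methoxyphenyl)-3-(3-isopropoxyphenoxy)acrylic acid
Conditions: LiOH·H2O, THF/MeOH/H2O, rt; then 1 M HCl, 0 °C
Reagents that add atoms: water (as aqueous lithium hydroxide), O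
Why: saponification, the classical way from β-aryloxyacrylic esters to the acids used for chromone ring closure; the carboxylate formed is no longer a Michael acceptor, which protects the enol ether.

**Step 10**
Reactants: 11 (E)-2-(5-bromo-2-isopropoxy-4-methoxyphenyl)-3-(3-isopropoxyphenoxy)acrylic acid
Product: 13 3-(5-bromo-2-isopropoxy-4-methoxyphenyl)-7-isopropoxychromen-4-one, via acid chloride 12 (not isolated)
Conditions: (COCl)2, cat. DMF, CH2Cl2, 0 °C to rt; then SnCl4, CH2Cl2, −78 to 0 °C
Reagents that add atoms: none
Why: Oxalyl chloride turns 11 into acid chloride 12, and SnCl4 ionises it to an acylium ion stabilised by the β-aryloxy oxygen (ArO+=CH–C(Ar')=C=O); in that form the Cα–Cβ bond is nearly single, so the E arrangement of 11 can rotate into the Z arrangement that is able to close. The ring carbon of the aryloxy ring that is ortho to the enol ether oxygen and para to the isopropoxy group then attacks the acyl carbon and rearomatises with loss of HCl, an intramolecular Friedel–Crafts acylation of the kind long used to cyclise 3-aryloxyacrylic acids to chromones. The pyranone closes in a 6-exo mode (exo-trig on the complexed acyl chloride, exo-dig on the free acylium) and forms C4–C4a. No stereocentre is created. The step needs closure para rather than ortho to the A-ring isopropoxy group, which the substrate secures because the ortho site lies between two oxygens and is the more hindered, while attack on the B ring would require a four-membered ring. SnCl4 at low temperature, rather than a harder Lewis acid, is chosen to keep both isopropyl ethers intact and to hold back dealkylative attack of the 2'-isopropoxy oxygen on the acyl group.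

**Step 11**
Reactants: 13 3-(5-bromo-2-isopropoxy-4-methoxyphenyl)-7-isopropoxychromen-4-one
Product: 14 3-(5-bromo-2-hydroxy-4-methoxyphenyl)-7-hydroxychromen-4-one
Conditions: BCl3 (excess), CH2Cl2, −78 to 0 °C; then MeOH, aq. NaHCO3
Reagents that add atoms: none
Why: Lewis-acid ether cleavage, in which BCl3 removes secondary isopropyl groups as 2-chloropropane far faster than it attacks a methyl ether that has no chelating carbonyl neighbour; the aryl bromide is inert, and the step precedes prenylation because the trisubstituted alkene would not tolerate BCl3.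

**Step 12**
Reactants: 14 3-(5-bromo-2-hydroxy-4-methoxyphenyl)-7-hydroxychromen-4-one; 15 tributyl(3-methylbut-2-enyl)stannane
Product: 16 3-[2-hydroxy-4-methoxy-5-(3-methylbut-2-enyl)phenyl]-7-hydroxychromen-4-one (CNP0180972.0)
Conditions: Pd(PPh3)4 (cat.), DMF, 100 °C, degassed
Reagents that add atoms: none
Why: Stille cross-coupling under neutral conditions, which tolerates free phenols and the chromone; coupling at the unsubstituted allyl terminus should give the linear prenyl group.

**Compound list**
1 | paeonol (2-hydroxy-4-methoxyacetophenone) | CC(=O)c1ccc(OC)cc1O | starting material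
2 | 1-(2-isopropoxy-4-methoxyphenyl)ethan-1-one | CC(=O)c1ccc(OC)cc1OC(C)C | intermediate
3 | 2-(2-isopropoxy-4-methoxyphenyl)-1-(morpholin-4-yl)ethane-1-thione | S=C(Cc1ccc(OC)cc1OC(C)C)N1CCOCC1 | intermediate
4 | 2-(2-isopropoxy-4-methoxyphenyl)acetic acid | OC(=O)Cc1ccc(OC)cc1OC(C)C | intermediate
5 | 2-(5-bromo-2-isopropoxy-4-methoxyphenyl)acetic acid | OC(=O)Cc1cc(Br)c(OC)cc1OC(C)C | intermediate
6 | methyl 2-(5-bromo-2-isopropoxy-4-methoxyphenyl)acetate | COC(=O)Cc1cc(Br)c(OC)cc1OC(C)C | intermediate
7 | methyl (Z)-2-(5-bromo-2-isopropoxy-4-methoxyphenyl)-3-hydroxyacrylate | COC(=O)/C(=C\O)c1cc(Br)c(OC)cc1OC(C)C | intermediate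
8 | methyl 2-(5-bromo-2-isopropoxy-4-methoxyphenyl)-3-chloroacrylate (E/Z mixture, geometry not assigned) | COC(=O)C(=CCl)c1cc(Br)c(OC)cc1OC(C)C | intermediate
9 | 3-isopropoxyphenol | CC(C)Oc1cccc(O)c1 | starting material
10 | methyl (E)-2-(5-bromo-2-isopropoxy-4-methoxyphenyl)-3-(3-isopropoxyphenoxy)acrylate | COC(=O)/C(=C/Oc1cccc(OC(C)C)c1)c1cc(Br)c(OC)cc1OC(C)C | intermediate
11 | (E)-2-(5-bromo-2-isopropoxy-4-methoxyphenyl)-3-(3-isopropoxyphenoxy)acrylic acid | OC(=O)/C(=C/Oc1cccc(OC(C)C)c1)c1cc(Br)c(OC)cc1OC(C)C | intermediate
12 | (E)-2-(5-bromo-2-isopropoxy-4-methoxyphenyl)-3-(3-isopropoxyphenoxy)acryloyl chloride | O=C(Cl)/C(=C/Oc1cccc(OC(C)C)c1)c1cc(Br)c(OC)cc1OC(C)C | intermediate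
13 | 3-(5-bromo-2-isopropoxy-4-methoxyphenyl)-7-isopropoxychromen-4-one | CC(C)Oc1ccc2c(c1)occ(-c1cc(Br)c(OC)cc1OC(C)C)c2=O | intermediate
14 | 3-(5-bromo-2-hydroxy-4-methoxyphenyl)-7-hydroxychromen-4-one | COc1cc(O)c(-c2coc3cc(O)ccc3c2=O)cc1Br | intermediate
15 | tributyl(3-methylbut-2-enyl)stannane | CCCC[Sn](CCCC)(CCCC)CC=C(C)C | starting material
16 | 3-[2-hydroxy-4-methoxy-5-(3-methylbut-2-enyl)phenyl]-7-hydroxychromen-4-one | COc1cc(O)c(-c2coc3cc(O)ccc3c2=O)cc1CC=C(C)C | target

**Step count**
Total: 12 steps. Longest linear sequence: 12 steps (paeonol 1 to 16); 9 and 15 are bought.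

**Steps most likely to fail**

1. Step 10 (ring closure). The 2'-isopropoxy oxygen lies five atoms from the activated acyl carbon whatever the alkene geometry. It may therefore add to the acylium and lose its isopropyl group, consuming the acid as a benzofuranone before rotation to the Z arrangement and C-acylation take place. Closure at the ring carbon between the two A-ring oxygens is a second possible leak.
Fallback: set out from bromo acid 5 and build the pyranone in the deoxybenzoin order instead. Acylation of resorcinol with 5 in BF3·OEt2 at about 80 °C should give 2-(5-bromo-2-isopropoxy-4-methoxyphenyl)-1-(2,4-dihydroxyphenyl)ethan-1-one F1. One-carbon insertion and ring closure with DMF, BF3·OEt2 and MsCl should give 3-(5-bromo-2-isopropoxy-4-methoxyphenyl)-7-hydroxychromen-4-one F2. BCl3 in CH2Cl2 then removes the one isopropyl group, and the route is rejoined at 14.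

2. Step 12 (prenylation). The allyl group may transpose during transmetalation or reductive elimination and give the 1,1-dimethylallyl isomer. The acidic phenols may also protodestannylate the allylstannane, and oxidative addition into the electron-rich aryl bromide may be slow.
Fallback: set out from 14 and mask the phenols, then build the prenyl group in two stages. Ac2O and pyridine should give 3-(2-acetoxy-5-bromo-4-methoxyphenyl)-4-oxochromen-7-yl acetate F3. Stille coupling with allyltributylstannane, which has no regiochemical ambiguity, should give 3-(2-acetoxy-5-allyl-4-methoxyphenyl)-4-oxochromen-7-yl acetate F4. Cross-metathesis with 2-methyl-2-butene and a second-generation Grubbs catalyst should give 3-[2-acetoxy-4-methoxy-5-(3-methylbut-2-enyl)phenyl]-4-oxochromen-7-yl acetate F5. K2CO3 in MeOH removes the acetates, and the route is rejoined at 16.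

3. Step 2 (Willgerodt–Kindler). Thioamide formation may be sluggish with the ortho-alkoxy-hindered ketone, and the mixture may tar at the temperature required.
Fallback: set out from ketone 2 and use an oxidative 1,2-aryl migration. Thallium(III) nitrate in MeOH/trimethyl orthoformate (or PhI(OAc)2/H2SO4 in trimethyl orthoformate) should give methyl 2-(2-isopropoxy-4-methoxyphenyl)acetate F6 directly. NBS in MeCN should brominate C5, and the route is rejoined at ester 6, which also bypasses steps 3 to 5.

**Further compounds**
F1 | step 10 | 2-(5-bromo-2-isopropoxy-4-methoxyphenyl)-1-(2,4-dihydroxyphenyl)ethan-1-one | O=C(Cc1cc(Br)c(OC)cc1OC(C)C)c1ccc(O)cc1O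
F2 | step 10 | 3-(5-bromo-2-isopropoxy-4-methoxyphenyl)-7-hydroxychromen-4-one | COc1cc(OC(C)C)c(-c2coc3cc(O)ccc3c2=O)cc1Br
F3 | step 12 | 3-(2-acetoxy-5-bromo-4-methoxyphenyl)-4-oxochromen-7-yl acetate | COc1cc(OC(C)=O)c(-c2coc3cc(OC(C)=O)ccc3c2=O)cc1Br
F4 | step 12 | 3-(2-acetoxy-5-allyl-4-methoxyphenyl)-4-oxochromen-7-yl acetate | COc1cc(OC(C)=O)c(-c2coc3cc(OC(C)=O)ccc3c2=O)cc1CC=C
F5 | step 12 | 3-[2-acetoxy-4-methoxy-5-(3-methylbut-2-enyl)phenyl]-4-oxochromen-7-yl acetate | COc1cc(OC(C)=O)c(-c2coc3cc(OC(C)=O)ccc3c2=O)cc1CC=C(C)C
F6 | step 2 | methyl 2-(2-isopropoxy-4-methoxyphenyl)acetate | COC(=O)Cc1ccc(OC)cc1OC(C)C
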